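(The constants are made up.)

Compare two rates.

    substrate → intermediate (k1 = 0.0889 h⁻¹)
    partner + intermediate ⇌ product (K2 = 7.5 M⁻¹, k2 = 0.0500 M⁻¹ h⁻¹)
    partner + protic impurity → quenched reagent (k3 = 18.8 M⁻¹ h⁻¹)

| flask | substrate | partner | protic impurity | time | remark |
|---|---|---|---|---|---|
| ash | 0.050 M | 0.250 M | 1.00 mM | 30 h | everything together in a closed stirred flask, run for 30 h |
| elm | 0.050 M | 0.250 M | 1.00 mM |  | one stirred flow tank at steady state, fed with the mixture as stated, mean residence time 30 h |
| maple | 0.050 M (fed, over 24.0 h) | 0.250 M | 1.00 mM | 30 h | a stirred flask in which substrate is dosed at a steady rate over 24.0 h without added volume, worked up at 30 h |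
| cedar | 0.050 M | 0.250 M (fed, over 24.0 h) | 1.00 mM | 30 h | a stirred flask in which partner is dosed at a steady rate over 24.0 h without added volume, worked up at 30 h |

* order of the set-ups by the amount of intermediate at the outlet or at the end, in percent of the substrate put in, highest first (ash / elm / maple / cedar)
* amount of intermediate at the outlet or at the end, in percent of the substrate put in, ash
* amount of intermediate at the outlet or at the end, in percent of the substrate put in, elm
* amount of intermediate at the outlet or at the end, in percent of the substrate put in, maple
* amount of intermediate at the outlet or at the end, in percent of the substrate put in, cedar

Intermediate is made by the first step and drained by the second. With partner at its full charge in ash, the rate constant of formation, 0.0889 h⁻¹, is larger than the first-order constant of the forward drain, 0.0125 h⁻¹, so we bracket intermediate between what has been formed and what the drain can have taken.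

Intermediate cannot exceed the substrate converted. That ceiling is 93.1% in ash and cedar, 72.7% in elm and 75.8% in maple.

For a floor, we integrate the forward rate as if converted substrate all sat as intermediate, with c_partner as dosed and nothing returning. In ash this gives 24.4% and in maple 11.8%. In cedar, with c_partner rising through the feed, it gives 17.7%. This drain allowance is an upper bound on the product in each of these flasks. The floors are therefore 75.4% in cedar and 64.0% in maple.

Ash and elm tighten further. We hold c_partner constant, a pseudo-first-order treatment, first at its charge and then at the lowest value the charges allow, 0.199 M, and count the way back. Ash then lies between 73.4% and 77.0%, and elm between 55.4% and 58.2%.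

So elm's upper bound stands below maple's floor. We put cedar above ash, with the same ceiling and a smaller allowance, but without proof, since cedar's floor stands lower than ash's upper bound. Ash and maple overlap, and we put ash first without proof.

The forecast gives cedar > ash > maple > elm, with 73.8% for ash, 55.9% for elm, 65.7% for maple and 78.3% for cedar, on the ground that “Dosing partner keeps that drain weak for most of the run”. Each value lies inside our bracket.

The simulation gives cedar > ash > maple > elm, with 73.8%, 55.9%, 65.7% and 78.3% in the same flasks, so the forecast stands. Ash and cedar end with the same 6.95% of substrate, and their gap stands as product, 19.2% against 14.8%.

Cedar's product is a reading of 0.838 of its allowance. The neighbouring cedar flask holds 0.15 M of partner, which scales the allowance to 10.6%. The same share then gives 8.88% of product and leaves 84.2% of intermediate. That neighbour ends with 9.19% of product and 83.9% of intermediate.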